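The route rests on disconnecting the C3a–C3b bond and both C8a–N bonds of the pyrrolo[2,3-b]indoline core. A chiral-phosphoric-acid interrupted Fischer indolization joins a 5-bromo-6-hydrazinylbenzofuran ester with a racemic N-methoxycarbonyl 3-prenyl-2-hydroxypyrrolidine (a masked α-branched aldehyde). In one operation it creates quaternary C3a, the indoline ring and the cis aminal C8a. It exploits two features: C3b is the only free carbon ortho to N8-bearing C7a, because C7 carries Br and C3b sits next to the furan-oxygen carbon C4; and the fully substituted C3a blocks indole formation, so N1 traps the 3H-indole. Ester-to-carbinol and carbamate-to-N-methyl conversions finish the synthesis.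

Key step: step 8

Remark on locants: pyrrolo[2,3-b]indoline numbering is used (N1, C2, C3, C3a, C3b, C4, C5, C6, C7, C7a, N8, C8a); the furan is fused on the C4–C5 bond with its oxygen on C4, C2' is the furan carbon next to oxygen and C3' the furan CH. In this numbering the target is (3aS,8aS).

Assumption: the sense of induction of a chiral phosphoric acid on an N–H aryl hydrazone cannot be predicted with confidence, so the catalyst enantiomer that delivers the (3aS,8aS) series is chosen in a first screen (both are available).

Step 1
Reactants: 1 2-hydroxy-4-nitrobenzaldehyde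
Product: 2 5-bromo-2-hydroxy-4-nitrobenzaldehyde
Conditions: Br2 (1.05 equiv), AcOH, 25 → 45 °C
Reagents that add atoms: bromine, BrBr
Why: Electrophilic aromatic bromination, in which the phenol directs to its para carbon C5 (also meta to the formyl group), while the only other activated site, C3, is wedged between OH and NO2, so monobromination at C5 should dominate.

Step 2
Reactants: 2 5-bromo-2-hydroxy-4-nitrobenzaldehyde; 3 methyl bromoacetate
Product: 5 methyl 5-bromo-6-nitrobenzofuran-2-carboxylate, via aryloxyacetate 4 (not isolated)
Conditions: K2CO3 (2.5 equiv), DMF, 25 °C then 90 °C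
Reagents that add atoms: none
Why: Williamson O-alkylation gives aryloxyacetate 4, whose acidic OCH2 group closes onto the ortho aldehyde by intramolecular aldol condensation (5-exo-trig) and dehydrates to the aromatic furan (Rap–Stoermer-type benzofuran synthesis); the weakly nucleophilic nitrophenoxide is consumed by the bromoacetate well before it could attack the nitro-activated C–Br bond.

Step 3
Reactants: 5 methyl 5-bromo-6-nitrobenzofuran-2-carboxylate
Product: 6 methyl 6-amino-5-bromobenzofuran-2-carboxylate
Conditions: Fe powder (5 equiv), AcOH/MeOH, 65 °C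
Reagents that add atoms: none
Why: Béchamp-type reduction with iron in acetic acid converts the nitro group to the amine by electron transfer and should not insert into the C–Br bond or touch the methyl ester.

Step 4
Reactants: 6 methyl 6-amino-5-bromobenzofuran-2-carboxylate
Product: 8 methyl 5-bromo-6-hydrazinylbenzofuran-2-carboxylate (free base), via diazonium chloride 7 (not isolated)
Conditions: NaNO2 (1.05 equiv), conc. HCl/AcOH/H2O, 0 °C; then SnCl2·2H2O (2.5 equiv), conc. HCl, 0 °C → rt; aq. NaHCO3, EtOAc
Reagents that add atoms: sodium nitrite, [Na+].[O-]N=O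
Why: Classical aryl hydrazine synthesis by diazotization and SnCl2 reduction of diazonium salt 7 in cold acid, which leaves ester and bromide alone; the free base is released so that no strong achiral acid is carried into step 8.

Step 5
Reactants: 9 pyrrolidin-2-one
Product: 10 methyl 2-oxopyrrolidine-1-carboxylate
Conditions: n-BuLi (1.05 equiv), THF, −78 °C; ClCO2Me (1.1 equiv), −78 → 0 °C
Reagents that add atoms: methyl chloroformate, COC(=O)Cl
Why: N-Acylation of the lithium lactamate with a chloroformate gives the imide-type carbamate, which acidifies C3–H for step 6, activates the ring carbonyl for step 7 and later supplies the N-methyl carbon.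

Step 6
Reactants: 10 methyl 2-oxopyrrolidine-1-carboxylate; 11 prenyl bromide (1-bromo-3-methylbut-2-ene)
Product: 12 racemic methyl 3-(3-methylbut-2-enyl)-2-oxopyrrolidine-1-carboxylate
Conditions: LiN(SiMe3)2 (1.05 equiv), THF, −78 °C; 11 (1.2 equiv), −78 → −20 °C
Reagents that add atoms: none
Why: Kinetic lithium enolate formation at C3 of the N-acyl lactam followed by SN2 alkylation with the reactive allylic bromide; the product is racemic by design because this centre is erased in step 8.

Step 7
Reactants: 12 racemic methyl 3-(3-methylbut-2-enyl)-2-oxopyrrolidine-1-carboxylate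
Product: 13 racemic methyl 2-hydroxy-3-(3-methylbut-2-enyl)pyrrolidine-1-carboxylate (mixture of diastereomers)
Conditions: LiEt3BH (1.1 equiv), THF, −78 °C; sat. aq. NaHCO3
Reagents that add atoms: none
Why: Partial hydride reduction of an N-acyl lactam, where the ring carbonyl is the more electrophilic one and its tetrahedral lithium alkoxide persists at −78 °C, so protonation should give the hemiaminal (both diastereomers usable) without over-reduction.

Step 8
Reactants: 8 methyl 5-bromo-6-hydrazinylbenzofuran-2-carboxylate; 13 racemic methyl 2-hydroxy-3-(3-methylbut-2-enyl)pyrrolidine-1-carboxylate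
Product: 17 methyl (3aS,8aS)-7-bromo-1-methoxycarbonyl-3a-(3-methylbut-2-enyl)-1,2,3,3a,8,8a-hexahydro-4,5-furo-fused pyrrolo[2,3-b]indole-2'-carboxylate, via hydrazone 14 (not isolated), via ene-hydrazine 15 (not isolated), via 3H-indole 16 (not isolated)
Conditions: 8 (1.0 equiv), 13 (1.3 equiv), chiral spirocyclic phosphoric acid 6,6'-bis(2,4,6-triisopropylphenyl)-1,1'-spirobiindan-7,7'-diyl hydrogen phosphate (10 mol%, enantiomer per the assumption), Amberlite CG50 (weakly acidic carboxylic resin), toluene, 25 → 45 °C
Reagents that add atoms: none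
Why: Proposed new method: acid opens hemiaminal 13 to the α-branched aldehyde, which condenses with 8 to hydrazone 14 and tautomerizes to ene-hydrazine 15 (erasing the racemic α-centre); the phosphate-bound, N-protonated ene-hydrazine then undergoes a [3,3] sigmatropic shift onto C3b, the arene rearomatizes, the anilinic nitrogen adds to the iminium carbon and ammonia leaves to give 3H-indole 16, which cannot aromatize and is captured by the carbamate N–H. The closest known reactions are the racemic interrupted Fischer indolization of N-carbamoyl 3-alkyl-2-hydroxypyrrolidines with aryl hydrazines and the chiral-phosphoric-acid Fischer indolization of N-protected aryl hydrazones of ketones run with a carboxylic resin as ammonia sink; new here is the enantioselective version on an aldehyde-derived N–H hydrazone. The indoline ring closes 5-exo-trig (N8 onto the exocyclic C8a=N+ unit) and the pyrrolidine ring closes 5-exo-trig (N1 onto the C8a=N8 bond of 16). C3a is set in the [3,3] step by the chiral phosphate, which is expected to hold the ene-hydrazinium through two N–H···O contacts while the E and Z ene-hydrazines interconvert through 14 (dynamic kinetic resolution under Curtin–Hammett control); C8a follows from C3a because only the cis 5,5-fusion is geometrically accessible. Regioselectivity is secured by the C7 bromine, which leaves C3b as the single ortho carbon, activated by the furan oxygen on C4 and little hindered because that oxygen is tied back in the ring; the non-basic carbamate cannot neutralize the catalyst, the aldehyde has no second enolizable side, and the ester stands in for the acid-labile furyl carbinol.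

Step 9
Reactants: 17 methyl (3aS,8aS)-7-bromo-1-methoxycarbonyl-3a-(3-methylbut-2-enyl)-1,2,3,3a,8,8a-hexahydro-4,5-furo-fused pyrrolo[2,3-b]indole-2'-carboxylate
Product: 19 (3aS,8aS)-7-bromo-2'-(2-hydroxypropan-2-yl)-1-methoxycarbonyl-3a-(3-methylbut-2-enyl)-1,2,3,3a,8,8a-hexahydro-4,5-furo-fused pyrrolo[2,3-b]indole, via methyl ketone 18 (not isolated)
Conditions: MeMgBr (4.5 equiv), THF, −78 → 0 °C; aq. NH4Cl
Reagents that add atoms: methylmagnesium bromide, C[Mg]Br
Why: Double Grignard addition to the ester through ketone 18; one equivalent is spent on N8–H, the carbamate is too poor an electrophile to react below 0 °C, and MeMgBr should not exchange with the aryl bromide.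

Step 10
Reactants: 19 (3aS,8aS)-7-bromo-2'-(2-hydroxypropan-2-yl)-1-methoxycarbonyl-3a-(3-methylbut-2-enyl)-1,2,3,3a,8,8a-hexahydro-4,5-furo-fused pyrrolo[2,3-b]indole
Product: 20 CNP0306513.1: (3aS,8aS)-7-bromo-2'-(2-hydroxypropan-2-yl)-1-methyl-3a-(3-methylbut-2-enyl)-1,2,3,3a,8,8a-hexahydro-4,5-furo-fused pyrrolo[2,3-b]indole
Conditions: AlH3·NMe2Et (4 equiv, toluene solution), THF, 0 °C → rt; aq. KNaC4H4O6 (potassium sodium tartrate)
Reagents that add atoms: none
Why: Hydride reduction of the methyl carbamate through the formamide and iminium stages should deliver N–CH3; amine-stabilized alane is electrophilic enough for the carbamate at 0 °C yet is not expected to reduce the aryl bromide or the trisubstituted alkene, and neither stereocentre takes part.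

Compound list
1 | 2-hydroxy-4-nitrobenzaldehyde | O=Cc1ccc([N+](=O)[O-])cc1O | starting material
2 | 5-bromo-2-hydroxy-4-nitrobenzaldehyde | O=Cc1cc(Br)c([N+](=O)[O-])cc1O | intermediate
3 | methyl bromoacetate | COC(=O)CBr | starting material
4 | methyl 2-(4-bromo-2-formyl-5-nitrophenoxy)acetate (forms in the flask in step 2) | COC(=O)COc1cc([N+](=O)[O-])c(Br)cc1C=O | intermediate
5 | methyl 5-bromo-6-nitrobenzofuran-2-carboxylate | COC(=O)c1cc2cc(Br)c([N+](=O)[O-])cc2o1 | intermediate
6 | methyl 6-amino-5-bromobenzofuran-2-carboxylate | COC(=O)c1cc2cc(Br)c(N)cc2o1 | intermediate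
7 | 5-bromo-2-(methoxycarbonyl)benzofuran-6-diazonium chloride (forms in the flask in step 4) | COC(=O)c1cc2cc(Br)c([N+]#N)cc2o1.[Cl-] | intermediate
8 | methyl 5-bromo-6-hydrazinylbenzofuran-2-carboxylate | COC(=O)c1cc2cc(Br)c(NN)cc2o1 | intermediate
9 | pyrrolidin-2-one | O=C1CCCN1 | starting material
10 | methyl 2-oxopyrrolidine-1-carboxylate | COC(=O)N1CCCC1=O | intermediate
11 | prenyl bromide (1-bromo-3-methylbut-2-ene) | CC(C)=CCBr | starting material
12 | racemic methyl 3-(3-methylbut-2-enyl)-2-oxopyrrolidine-1-carboxylate | COC(=O)N1CCC(CC=C(C)C)C1=O | intermediate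
13 | racemic methyl 2-hydroxy-3-(3-methylbut-2-enyl)pyrrolidine-1-carboxylate (diastereomer mixture) | COC(=O)N1CCC(CC=C(C)C)C1O | intermediate
14 | hydrazone of 4-(methoxycarbonylamino)-2-(3-methylbut-2-enyl)butanal with 8 (racemic, E/Z mixture; forms in the flask in step 8) | COC(=O)NCCC(CC=C(C)C)C=NNc1cc2oc(C(=O)OC)cc2cc1Br | intermediate
15 | ene-hydrazine tautomer of 14 (E/Z mixture; forms in the flask in step 8) | COC(=O)NCCC(CC=C(C)C)=CNNc1cc2oc(C(=O)OC)cc2cc1Br | intermediate
16 | (S)-configured 3H-indole: the C8a=N8 imine form of 17 with a free CH2CH2NHCO2Me chain on the quaternary carbon (forms in the flask in step 8) | CC(C)=CC[C@@]1(CCNC(=O)OC)C=Nc2c(Br)cc3cc(C(=O)OC)oc3c21 | intermediate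
17 | methyl (3aS,8aS)-7-bromo-1-methoxycarbonyl-3a-(3-methylbut-2-enyl)-1,2,3,3a,8,8a-hexahydro-4,5-furo-fused pyrrolo[2,3-b]indole-2'-carboxylate | CC(C)=CC[C@@]12CCN(C(=O)OC)[C@@H]1Nc1c(Br)cc3cc(C(=O)OC)oc3c12 | intermediate
18 | (3aS,8aS)-2'-acetyl analogue of 17 (methyl ketone; forms in the flask in step 9) | CC(C)=CC[C@@]12CCN(C(=O)OC)[C@@H]1Nc1c(Br)cc3cc(C(C)=O)oc3c12 | intermediate
19 | (3aS,8aS)-7-bromo-2'-(2-hydroxypropan-2-yl)-1-methoxycarbonyl-3a-(3-methylbut-2-enyl)-1,2,3,3a,8,8a-hexahydro-4,5-furo-fused pyrrolo[2,3-b]indole | CC(C)=CC[C@@]12CCN(C(=O)OC)[C@@H]1Nc1c(Br)cc3cc(C(C)(C)O)oc3c12 | intermediate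
20 | CNP0306513.1, (3aS,8aS)-7-bromo-2'-(2-hydroxypropan-2-yl)-1-methyl-3a-(3-methylbut-2-enyl)-1,2,3,3a,8,8a-hexahydro-4,5-furo-fused pyrrolo[2,3-b]indole | CC(C)=CC[C@@]12CCN(C)[C@@H]1Nc1c(Br)cc3cc(C(C)(C)O)oc3c12 | target

Total step count: 10. Longest linear sequence: 7 steps (steps 1, 2, 3, 4, 8, 9, 10); the lactam branch (steps 5 to 7) joins at step 8.

Steps most likely to fail

Step 8 (bears the new-method label).
- What may go wrong: poor facial selectivity in the [3,3] shift because the ene-hydrazine carries a free N–H; a racemic background reaction on the resin; slow turnover if ammonia is not removed from the phosphoric acid.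
- Fallback (known chemistry): set out from 8 and 13 and run the racemic interrupted Fischer indolization in AcOH/H2O (1:1) at 60–80 °C. This should give the racemic cis-fused carbamate ester F1. Preparative chiral-phase supercritical fluid chromatography (amylose tris(3,5-dimethylphenylcarbamate) phase, CO2/MeOH) then separates the (3aS,8aS) enantiomer, which is 17, from the (3aR,8aR) antipode F2. The route resumes at 17.

Step 10.
- What may go wrong: over-reduction (hydrodebromination, or reductive opening of the N1–C8a–N8 aminal) and Lewis-acid ionization of the tertiary furyl carbinol leading to elimination or hydrogenolysis.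
- Fallback: set out from 19 and remove the methoxycarbonyl group with LiB(sec-Bu)3H (L-Selectride, THF, reflux; hydride attack on the O-methyl group, the carbamate salt losing CO2 on aq. NH4Cl work-up). This gives the N1–H aminal (3aS,8aR)-7-bromo-2'-(2-hydroxypropan-2-yl)-3a-(3-methylbut-2-enyl)-1,2,3,3a,8,8a-hexahydro-4,5-furo-fused pyrrolo[2,3-b]indole F3; its C8a descriptor changes only because the priorities change, the geometry is unchanged. Reductive methylation with aqueous formaldehyde (1.1 equiv) and NaBH(OAc)3 in MeCN at 0 °C → rt then returns to 20, since the aliphatic N1 should react far faster than the hindered, ortho-brominated anilinic N8.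

Step 6.
- What may go wrong: double alkylation, transfer of the methoxycarbonyl group between enolate and imide (Claisen-type self-acylation), and ring opening of the N-acyl lactam.
- Fallback: set out from 9 and reverse the order of acylation and alkylation. Silylation (Me3SiCl, Et3N, toluene) gives 1-(trimethylsilyl)pyrrolidin-2-one F4. Enolization with LiN(iPr)2 (THF, −78 °C) and alkylation with 11 gives 3-(3-methylbut-2-enyl)-1-(trimethylsilyl)pyrrolidin-2-one F5. F5 loses silicon on aqueous methanolic work-up to give racemic 3-(3-methylbut-2-enyl)pyrrolidin-2-one F6. N-Acylation as in step 5 (n-BuLi, ClCO2Me, THF, −78 °C) comes back to 12.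

Further compounds
F1 | step 8 | racemic cis-fused methyl 7-bromo-1-methoxycarbonyl-3a-(3-methylbut-2-enyl)-1,2,3,3a,8,8a-hexahydro-4,5-furo-fused pyrrolo[2,3-b]indole-2'-carboxylate (both enantiomers, drawn without wedges) | CC(C)=CCC12CCN(C(=O)OC)C1Nc1c(Br)cc3cc(C(=O)OC)oc3c12
F2 | step 8 | (3aR,8aR) antipode of 17 | CC(C)=CC[C@]12CCN(C(=O)OC)[C@H]1Nc1c(Br)cc3cc(C(=O)OC)oc3c12
F3 | step 10 | (3aS,8aR)-7-bromo-2'-(2-hydroxypropan-2-yl)-3a-(3-methylbut-2-enyl)-1,2,3,3a,8,8a-hexahydro-4,5-furo-fused pyrrolo[2,3-b]indole (N1–H) | CC(C)=CC[C@@]12CCN[C@@H]1Nc1c(Br)cc3cc(C(C)(C)O)oc3c12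
F4 | step 6 | 1-(trimethylsilyl)pyrrolidin-2-one | C[Si](C)(C)N1CCCC1=O
F5 | step 6 | racemic 3-(3-methylbut-2-enyl)-1-(trimethylsilyl)pyrrolidin-2-one | C[Si](C)(C)N1CCC(CC=C(C)C)C1=O
F6 | step 6 | racemic 3-(3-methylbut-2-enyl)pyrrolidin-2-one | CC(C)=CCC1CCNC1=O
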